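What is slow in this chemistry? Other capture product is still climbing in Sunday's run at 10.0 min, so its supply is slow, and the question is what that slowness does to a ratio.

| flask | substrate | first nucleophile | second nucleophile | remark | time |
|---|---|---|---|---|---|
| Sunday's | 0.025 M | 0.20 M | 0.045 M | run made earlier |  |
| Monday's | 0.038 M | 0.20 M | 0.045 M | run made earlier |  |
| flask | 0.050 M | 0.200 M | 0.0450 M |  | 20 min |

- Sunday's (time / min: target / %, other capture product / %): 2.50: 10.1, 7.9; 5.00: 7.6, 12.9; 6.00: 6.0, 14.2; 10.0: 2.8, 18.2; 12.0: 3.2, 18.8; 15.0: 0.6, 21.6
- Monday's (time / min: target / %, other capture product / %): 1.33: 6.4, 5.2; 2.00: 8.0, 6.0; 3.00: 11.0, 7.4; 5.00: 7.0, 12.5; 6.00: 6.8, 13.6; 10.0: 3.7, 15.9; 15.0: 2.7, 21.6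

(standard deviation of a reading: 1 percentage point)

- share of target in target plus other capture product at 12 s
- share of target in target plus other capture product at 2.0 min
- share of target in target plus other capture product at 20 min

- the numbers in the tables scatter with a standard deviation of 1 percentage point

What do you carry? The ratio of target to other capture product at a fixed clock time, since the share asked for follows from it.

Does the flask's larger substrate charge change that ratio? Take the balance of second nucleophile, charged below substrate in the flask, 0.0450 M against 0.050 M. At 15.0 min other capture product reads 21.6% on Sunday and 21.6% on Monday, level although Monday charged more substrate. If the flask reaches that percentage, with one second nucleophile each, I reckon capture there at 0.0108 M, about a quarter of the second nucleophile charged.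

But might the rest of the substrate eat second nucleophile? Then the two runs should part. At 5.00 min their ratios read 0.589 and 0.560, and later target readings lie too near the scatter to say otherwise. So I pool them.

And the numbers? Monday gives 1.33 at 2.00 min, and the pooled runs give 0.575 at 5.00 min and 0.0764 at 15.0 min. The logarithm falls at 0.280 /min first, then more slowly at 0.202 /min. Running these lines out, I expect a ratio of 2.21 at 12 s, a share of 68.8%; 57.1% at 2.0 min; and 0.0278 at 20 min, a share of 2.70%. Monday's first reading, a ratio of 1.23 at 1.33 min, lies below the early line, and the late line rests on target readings of 0.6% and 2.7% against a scatter of 1 point.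

Assuming both products share one parent, the ratio at 20 min divided by the charged c(first nucleophile)/c(second nucleophile) is a factor for that clock time, 0.00627.

The forecast gave 62%, 61% and 40%, holding that “late conversion stalls”; these figures differ from mine.

The flask gives 69.7%, 57.5% and 2.41%.

    substrate + intermediate → side product (k = 0.140 /M/s)
    target → over-reaction product (k = 0.0150 /s)
    substrate → intermediate (k = 0.00300 /s)
    second nucleophile + intermediate → other capture product (k = 0.520 /M/s)
    first nucleophile + intermediate → target (k = 0.280 /M/s)
    second nucleophile ⇌ dormant form (K = 0.400, k = 0.00350 /s)

In the flask, target's half-life by its turning into over-reaction product is 0.770 min, shorter than substrate's 3.9 min by its turning into intermediate. At 20 min the flask's ratio, divided as before, is 0.00556 against my 0.00627.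

In the neighbour flask with 0.080 M of first nucleophile, the factor 0.00627 gives a ratio of 0.0111, a share of 1.10%. The computed share there is 1.10%.

All runs are calculated for substances that don't exist.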